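## Retrosynthetic overview

1. The last ring (pyran of quinolone A, O–C-c bond) is closed by acid-catalysed addition of the 4-OH of quinolone A across the pyran alkene of quinolone B; the tertiary carbinol comes from a methyl ketone and MeMgBr.
2. The key C–C bond (C-3 of quinolone A to C-a) is made by an intermolecular, amine-catalysed enantioselective Michael addition of hydroxyquinolone 6 to dienone 12; C-a then controls C-b and C-c.
3. Dienone 12 comes from veprisine 8 by bromination and Heck coupling; 8 comes from 6 and 3-methylbut-2-enal (Knoevenagel/6π closure of the pyran of quinolone B).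
4. Quinolone 6 (used twice) comes from 2,3-dimethoxyaniline by N-methylation, acylation with Meldrum's acid and Friedel–Crafts ring closure.
5. Ring order: quinolone, then pyran of B (ring 2), then pyran of A (ring 1) last.

Labels: C-a = CH carrying the 2-hydroxy-2-methylpropyl chain; C-b = ring-fusion CH bonded to CMe2; C-c = ring-fusion O–CH bonded to C-3 of quinolone B. Target: C-a (S), C-b (S), C-c (R), cis ring fusion, chain on C-a trans to CMe2.

Assumption: the (S,S)-diamine in step 8 gives the (S) adduct as it does for warfarin (recalled, not derived); if the sense is reversed for dienone 12, the (R,R)-diamine is used with no other change.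

## Route

Step 1
Reactants: 1 2,3-dimethoxyaniline
Product: 2 N-(2,3-dimethoxyphenyl)formamide
Conditions: HCO2H (3 equiv), toluene, reflux, Dean–Stark
Reagents that add atoms: formic acid, O=CO
Why: Dehydrative N-formylation of an aniline is clean and stops at the mono-amide, which fixes mono-methylation for the next step.

Step 2
Reactants: 2 N-(2,3-dimethoxyphenyl)formamide
Product: 3 2,3-dimethoxy-N-methylaniline
Conditions: LiAlH4 (2 equiv), THF, reflux; Fieser work-up
Reagents that add atoms: none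
Why: Hydride reduction of a formanilide to the N-methylaniline (amide reduction); aryl methyl ethers are inert.

Step 3
Reactants: 3 2,3-dimethoxy-N-methylaniline; 4 Meldrum's acid (2,2-dimethyl-1,3-dioxane-4,6-dione)
Product: 5 3-[(2,3-dimethoxyphenyl)(methyl)amino]-3-oxopropanoic acid
Conditions: toluene, 90 °C, 4 h
Reagents that add atoms: none
Why: Nucleophilic ring opening of Meldrum's acid by the amine (acylation with loss of acetone) gives the malonamic acid without over-acylation.

Step 4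
Reactants: 5 3-[(2,3-dimethoxyphenyl)(methyl)amino]-3-oxopropanoic acid
Product: 6 4-hydroxy-7,8-dimethoxy-1-methylquinolin-2(1H)-one
Conditions: P2O5/MeSO3H (1:10 w/w), 70 °C, 2 h; ice-water
Reagents that add atoms: none
Why: Intramolecular Friedel–Crafts acylation at the only free position ortho to nitrogen (para to a methoxy group) gives the 4-hydroxy-2-quinolone.

Step 5
Reactants: 6 4-hydroxy-7,8-dimethoxy-1-methylquinolin-2(1H)-one; 7 3-methylbut-2-enal
Product: 8 7,8-dimethoxy-2,2,6-trimethyl-2,6-dihydro-5H-pyrano[3,2-c]quinolin-5-one (veprisine)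
Conditions: ethylenediammonium diacetate (20 mol %), CH2Cl2, 40 °C
Reagents that add atoms: none
Why: Knoevenagel condensation at C-3 followed by oxa-6π electrocyclisation (formal [3+3]) is the standard flindersine-type pyran annulation and gives the angular 2-quinolone isomer.

Step 6
Reactants: 8 veprisine
Product: 10 3-bromo-7,8-dimethoxy-2,2,6-trimethyl-2,6-dihydro-5H-pyrano[3,2-c]quinolin-5-one, via trans-3,4-dibromide 9 (not isolated)
Conditions: Br2 (1.0 equiv), CH2Cl2, −78 °C; then 1,8-diazabicyclo[5.4.0]undec-7-ene (2.2 equiv), −78 °C → rt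
Reagents that add atoms: bromine, BrBr
Why: Anti-addition of bromine to the electron-rich pyran alkene, then dehydrobromination through the C-4 cation stabilised by the quinolone, leaves the vinylic 3-bromide (bromination–dehydrobromination).

Step 7
Reactants: 10 3-bromoveprisine; 11 but-3-en-2-one (methyl vinyl ketone, 3 equiv)
Product: 12 (E)-4-(7,8-dimethoxy-2,2,6-trimethyl-5-oxo-5,6-dihydro-2H-pyrano[3,2-c]quinolin-3-yl)but-3-en-2-one
Conditions: Pd(OAc)2 (5 mol %), Bu4NCl (1 equiv), NaHCO3 (2.5 equiv), DMF, 70 °C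
Reagents that add atoms: none
Why: Heck coupling of a vinyl bromide with an enone under phosphine-free phase-transfer conditions gives the (E)-dienone by syn-insertion and syn-β-hydride elimination.

Step 8
Reactants: 6 4-hydroxy-7,8-dimethoxy-1-methylquinolin-2(1H)-one (1.2 equiv); 12 dienone
Product: 13 3-[(1S)-1-(7,8-dimethoxy-2,2,6-trimethyl-5-oxo-5,6-dihydro-2H-pyrano[3,2-c]quinolin-3-yl)-3-oxobutyl]-4-hydroxy-7,8-dimethoxy-1-methylquinolin-2(1H)-one (open keto form; equilibrates with its cyclic hemiketal)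
Conditions: (1S,2S)-1,2-diphenylethane-1,2-diamine (20 mol %), AcOH (10 equiv), THF, 25–40 °C, 3–5 d; recrystallise
Reagents that add atoms: none
Why: Warfarin-type asymmetric Michael addition: the primary amine forms the ketiminium of the enone, and C-3 of 6 adds 1,4 to the β-carbon (the trisubstituted δ-carbon blocks 1,6-addition) on the face set by the diamine, giving C-a (S).

Step 9
Reactants: 13 Michael adduct
Product: 14 3-[(1S)-1-(7,8-dimethoxy-2,2,6-trimethyl-5-oxo-5,6-dihydro-2H-pyrano[3,2-c]quinolin-3-yl)-3-hydroxy-3-methylbutyl]-4-hydroxy-7,8-dimethoxy-1-methylquinolin-2(1H)-one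
Conditions: CeCl3 (anhydrous, 4 equiv), MeMgBr (5 equiv), THF, −78 → 0 °C; aq. NH4Cl
Reagents that add atoms: methylmagnesium bromide, C[Mg]Br
Why: Cerium-mediated Grignard 1,2-addition to the methyl ketone; the first equivalent forms the quinolonate, which frees the ketone from the hemiketal and suppresses retro-Michael, and the vinylogous carbamate carbonyls do not react.

Step 10
Reactants: 14 diol
Product: 16 3-[(1S)-3-[(tert-butyldimethylsilyl)oxy]-1-(7,8-dimethoxy-2,2,6-trimethyl-5-oxo-5,6-dihydro-2H-pyrano[3,2-c]quinolin-3-yl)-3-methylbutyl]-4-hydroxy-7,8-dimethoxy-1-methylquinolin-2(1H)-one, via bis-silyl ether 15 (not isolated)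
Conditions: TBSOTf (2.5 equiv), 2,6-lutidine (4 equiv), CH2Cl2, 0 °C → rt; then MeOH, K2CO3 (0.2 equiv), 0 °C
Reagents that add atoms: tert-butyldimethylsilyl trifluoromethanesulfonate, CC(C)(C)[Si](C)(C)OS(=O)(=O)C(F)(F)F
Why: Silyl triflate silylates both hydroxyls, and mild methanolysis then removes only the labile enol (vinylogous ester) silyl group, masking the tertiary carbinol that would otherwise trap the cation of step 11 (silyl protection with selective desilylation).

Step 11
Reactants: 16 mono-silyl ether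
Product: 17 O-tert-butyldimethylsilyl ether of the target, C-a (S), C-b (S), C-c (R)
Conditions: (1S)-camphor-10-sulfonic acid (20 mol %), CH2Cl2, 0 °C → rt
Reagents that add atoms: none
Why: Intramolecular Markovnikov hydroalkoxylation: protonation at C-b gives the C-c cation stabilised by quinolone B, which the 4-OH of quinolone A captures in a six-membered cis-fusing closure, with the C-a chain held anti to the gem-dimethyl group (A(1,2) strain) so that C-b (S) and C-c (R) follow from C-a.

Step 12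
Reactants: 17 silyl ether
Product: 18 target CNP0160874.2
Conditions: Bu4NF (3 equiv), THF, 40 °C
Reagents that add atoms: none
Why: Fluoride-mediated desilylation of the tertiary silyl ether under non-acidic conditions leaves the acid-labile O–C-c bond and all three stereocentres untouched.

## Compound list

1 | 2,3-dimethoxyaniline | Nc1cccc(OC)c1OC | starting material
2 | N-(2,3-dimethoxyphenyl)formamide | O=CNc1cccc(OC)c1OC | intermediate
3 | 2,3-dimethoxy-N-methylaniline | CNc1cccc(OC)c1OC | intermediate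
4 | Meldrum's acid (2,2-dimethyl-1,3-dioxane-4,6-dione) | CC1(C)OC(=O)CC(=O)O1 | starting material
5 | 3-[(2,3-dimethoxyphenyl)(methyl)amino]-3-oxopropanoic acid | CN(C(=O)CC(=O)O)c1cccc(OC)c1OC | intermediate
6 | 4-hydroxy-7,8-dimethoxy-1-methylquinolin-2(1H)-one | COc1ccc2c(O)cc(=O)n(C)c2c1OC | intermediate
7 | 3-methylbut-2-enal | CC(C)=CC=O | starting material
8 | 7,8-dimethoxy-2,2,6-trimethyl-2,6-dihydro-5H-pyrano[3,2-c]quinolin-5-one (veprisine) | COc1ccc2c3c(c(=O)n(C)c2c1OC)C=CC(C)(C)O3 | intermediate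
9 | (±)-trans-3,4-dibromo-7,8-dimethoxy-2,2,6-trimethyl-2,3,4,6-tetrahydro-5H-pyrano[3,2-c]quinolin-5-one (racemic; one enantiomer drawn; not isolated) | COc1ccc2c3c(c(=O)n(C)c2c1OC)[C@@H](Br)[C@H](Br)C(C)(C)O3 | intermediate
10 | 3-bromo-7,8-dimethoxy-2,2,6-trimethyl-2,6-dihydro-5H-pyrano[3,2-c]quinolin-5-one | COc1ccc2c3c(c(=O)n(C)c2c1OC)C=C(Br)C(C)(C)O3 | intermediate
11 | but-3-en-2-one (methyl vinyl ketone) | CC(=O)C=C | starting material
12 | (E)-4-(7,8-dimethoxy-2,2,6-trimethyl-5-oxo-5,6-dihydro-2H-pyrano[3,2-c]quinolin-3-yl)but-3-en-2-one | COc1ccc2c3c(c(=O)n(C)c2c1OC)C=C(/C=C/C(C)=O)C(C)(C)O3 | intermediate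
13 | 3-[(1S)-1-(7,8-dimethoxy-2,2,6-trimethyl-5-oxo-5,6-dihydro-2H-pyrano[3,2-c]quinolin-3-yl)-3-oxobutyl]-4-hydroxy-7,8-dimethoxy-1-methylquinolin-2(1H)-one | COc1ccc2c(O)c(c(=O)n(C)c2c1OC)[C@@H](CC(C)=O)C1=Cc2c(c3ccc(OC)c(OC)c3n(C)c2=O)OC1(C)C | intermediate
14 | 3-[(1S)-1-(7,8-dimethoxy-2,2,6-trimethyl-5-oxo-5,6-dihydro-2H-pyrano[3,2-c]quinolin-3-yl)-3-hydroxy-3-methylbutyl]-4-hydroxy-7,8-dimethoxy-1-methylquinolin-2(1H)-one | COc1ccc2c(O)c(c(=O)n(C)c2c1OC)[C@@H](CC(C)(C)O)C1=Cc2c(c3ccc(OC)c(OC)c3n(C)c2=O)OC1(C)C | intermediate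
15 | bis(tert-butyldimethylsilyl) ether of 14 (4-O-silyl and tertiary O-silyl; not isolated) | COc1ccc2c(O[Si](C)(C)C(C)(C)C)c(c(=O)n(C)c2c1OC)[C@@H](CC(C)(C)O[Si](C)(C)C(C)(C)C)C1=Cc2c(c3ccc(OC)c(OC)c3n(C)c2=O)OC1(C)C | intermediate
16 | 3-[(1S)-3-[(tert-butyldimethylsilyl)oxy]-1-(7,8-dimethoxy-2,2,6-trimethyl-5-oxo-5,6-dihydro-2H-pyrano[3,2-c]quinolin-3-yl)-3-methylbutyl]-4-hydroxy-7,8-dimethoxy-1-methylquinolin-2(1H)-one | COc1ccc2c(O)c(c(=O)n(C)c2c1OC)[C@@H](CC(C)(C)O[Si](C)(C)C(C)(C)C)C1=Cc2c(c3ccc(OC)c(OC)c3n(C)c2=O)OC1(C)C | intermediate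
17 | O-tert-butyldimethylsilyl ether of the target: cis-fused bis(pyranoquinolinone), C-a (S), C-b (S), C-c (R) | COc1ccc2c3c(c(=O)n(C)c2c1OC)[C@@H](CC(C)(C)O[Si](C)(C)C(C)(C)C)[C@H]1[C@@H](O3)c2c(c3ccc(OC)c(OC)c3n(C)c2=O)OC1(C)C | intermediate
18 | CNP0160874.2: cis-fused bis(7,8-dimethoxy-N-methylpyrano[3,2-c]quinolinone) with a 2-hydroxy-2-methylpropyl chain on C-a; C-a (S), C-b (S), C-c (R) | COc1ccc2c3c(c(=O)n(C)c2c1OC)[C@@H](CC(C)(C)O)[C@H]1[C@@H](O3)c2c(c3ccc(OC)c(OC)c3n(C)c2=O)OC1(C)C | target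

## Summary

Total steps: 12. Longest linear sequence: 12 (1 → 18; quinolone 6 is used in steps 5 and 8).

Three steps most likely to fail:

Step 8 (Michael addition to a hindered, donor-substituted dienone; rate and ee at risk). The fallback sets out from bromide 10 and quinolone 6 and comes back at 13. Heck coupling of 10 with acrolein (Pd(OAc)2, Bu4NCl, NaHCO3, DMF, 50 °C) gives the more electrophilic dienal (E)-3-(7,8-dimethoxy-2,2,6-trimethyl-5-oxo-5,6-dihydro-2H-pyrano[3,2-c]quinolin-3-yl)prop-2-enal F2. Secondary-amine iminium catalysis with (S)-2-[diphenyl(trimethylsilyloxy)methyl]pyrrolidine (20 mol %, CH2Cl2, rt) adds 6 to the face away from the silyloxydiphenylmethyl group and gives, after hemiacetalisation, the lactol (4S)-4-(7,8-dimethoxy-2,2,6-trimethyl-5-oxo-5,6-dihydro-2H-pyrano[3,2-c]quinolin-3-yl)-2-hydroxy-7,8-dimethoxy-6-methyl-2,3,4,6-tetrahydro-5H-pyrano[3,2-c]quinolin-5-one F3. Excess MeMgBr (THF, 0 °C) opens the lactol to the secondary alcohol 3-[(1S)-1-(7,8-dimethoxy-2,2,6-trimethyl-5-oxo-5,6-dihydro-2H-pyrano[3,2-c]quinolin-3-yl)-3-hydroxybutyl]-4-hydroxy-7,8-dimethoxy-1-methylquinolin-2(1H)-one F4, and SO3·pyridine/DMSO/Et3N oxidation gives 13.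

Step 11 (acid ring closure; risks are silyl ether loss or participation, closure through the C-2 oxygen of quinolone A, or the C-b/C-c epimer). The fallback sets out from 16 and comes back at 17. Bromoetherification with N-bromosuccinimide and NaHCO3 (CH2Cl2, −20 °C) activates only the pyran alkene, and anti-addition of the enol oxygen and bromine gives the bromo ether, the C-b bromide of 17, F5. Radical debromination (Bu3SnH, 2,2'-azobis(2-methylpropionitrile), toluene, 80 °C) delivers hydrogen to C-b from the convex face of the cis-fused bicycle and gives 17.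

Step 7 (Heck coupling of a hindered vinyl bromide with a polymerisable enone). The fallback sets out from 10 and comes back at 12. Reductive carbonylation (Pd(OAc)2, di(1-adamantyl)-n-butylphosphine, CO/H2 5 bar, N,N,N',N'-tetramethylethylenediamine, toluene, 100 °C) gives the non-enolisable aldehyde 7,8-dimethoxy-2,2,6-trimethyl-5-oxo-5,6-dihydro-2H-pyrano[3,2-c]quinoline-3-carbaldehyde F1. Claisen–Schmidt aldol condensation with acetone (aq. NaOH, acetone, 0 °C → rt) gives 12.

## Further compounds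

F1 | step 7 | 7,8-dimethoxy-2,2,6-trimethyl-5-oxo-5,6-dihydro-2H-pyrano[3,2-c]quinoline-3-carbaldehyde | COc1ccc2c3c(c(=O)n(C)c2c1OC)C=C(C=O)C(C)(C)O3
F2 | step 8 | (E)-3-(7,8-dimethoxy-2,2,6-trimethyl-5-oxo-5,6-dihydro-2H-pyrano[3,2-c]quinolin-3-yl)prop-2-enal | COc1ccc2c3c(c(=O)n(C)c2c1OC)C=C(/C=C/C=O)C(C)(C)O3
F3 | step 8 | (4S)-4-(7,8-dimethoxy-2,2,6-trimethyl-5-oxo-5,6-dihydro-2H-pyrano[3,2-c]quinolin-3-yl)-2-hydroxy-7,8-dimethoxy-6-methyl-2,3,4,6-tetrahydro-5H-pyrano[3,2-c]quinolin-5-one (anomer mixture) | COc1ccc2c3c(c(=O)n(C)c2c1OC)[C@@H](CC(O)O3)C1=Cc2c(c3ccc(OC)c(OC)c3n(C)c2=O)OC1(C)C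
F4 | step 8 | 3-[(1S)-1-(7,8-dimethoxy-2,2,6-trimethyl-5-oxo-5,6-dihydro-2H-pyrano[3,2-c]quinolin-3-yl)-3-hydroxybutyl]-4-hydroxy-7,8-dimethoxy-1-methylquinolin-2(1H)-one (carbinol epimers) | COc1ccc2c(O)c(c(=O)n(C)c2c1OC)[C@@H](CC(C)O)C1=Cc2c(c3ccc(OC)c(OC)c3n(C)c2=O)OC1(C)C
F5 | step 11 | C-b bromide of silyl ether 17 (bromine in place of the C-b hydrogen, anti to the new O–C-c bond) | COc1ccc2c3c(c(=O)n(C)c2c1OC)[C@@H](CC(C)(C)O[Si](C)(C)C(C)(C)C)[C@@]1(Br)[C@@H](O3)c2c(c3ccc(OC)c(OC)c3n(C)c2=O)OC1(C)C
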